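- A partner molecule that the protic impurity has quenched cannot end up in product.

    substrate + partner + catalyst ⇌ product + catalyst, rate k1*[substrate]*[partner]*[catalyst] forward; the back reaction follows from the equilibrium constant (K1 = 36000 /M, k1 = 9.9 × 10⁷ /M²/s)
    partner + protic impurity → quenched reagent (k2 = 510 /M/s)

in all of them: partner 0.600 mM; protic impurity 0.150 mM; catalyst 2.5 µM
- Thursday's: substrate 5.0 × 10⁻⁴ M; a single well-mixed tank run continuously and read at steady state, 15 s in it on average
- Tuesday's: substrate 5.0 × 10⁻⁴ M; a single well-mixed tank run continuously and read at steady state, 75.0 s in it on average
- Saturday's: substrate 5.0 × 10⁻⁴ M (fed, over 12.0 s); a stirred flask in which substrate is dosed at a steady rate over 12.0 s without added volume, worked up at 15 s; time 15 s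
- Wednesday's: substrate 5.0 × 10⁻⁴ M; a closed flask charged with all of it at once and left for 15 s; time 15 s

- the stated concentrations are those of everything mixed, before any reaction; amounts are the same in each set-up
- the feed brings no volume worth counting
- run time (Saturday's): 15 s

- the set-up with the highest amount of product at the outlet or at the end, in percent of the substrate put in ("none" if the first two lie within 2 percentage points) (Thursday's / Tuesday's / Saturday's / Wednesday's / none)
- amount of product at the outlet or at the end, in percent of the substrate put in, Thursday's
- amount of product at the outlet or at the end, in percent of the substrate put in, Tuesday's
- amount of product at the outlet or at the end, in percent of the substrate put in, Saturday's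
- amount of product at the outlet or at the end, in percent of the substrate put in, Wednesday's

- I follow one partner molecule to its fork. The catalyst stays at its charge, so I define s, the selectivity factor, as the coupling rate constant times the catalyst over the quench rate constant, 0.485. The forward odds of coupling against quenching are then s times substrate over impurity.
- I draw Wednesday's flask. At the charge the forward odds are 1.62.
- Wednesday's substrate starts with a forward half-life of 4.67 s. Counting both forward steps at the charge, partner starts with a lifetime of 4.99 s, and I expect the knee of the curve near there.
- Let a and h be the fractions of substrate and impurity left. Forward only, the fork gives a = h^s. Since s is less than one, impurity thins faster in proportion, and the odds tilt towards substrate as Wednesday's flask runs.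
- If the impurity takes its whole charge, 4.50 × 10⁻⁴ M of partner faces 5.0 × 10⁻⁴ M of substrate. Partner is then the limiting reagent, and forward coupling tops out at 90.0 %. With the way back counted, the equilibrium of that case gives 74.1 %.
- In Saturday's flask the odds are even at substrate 3.09 × 10⁻⁴ M, with the impurity as charged. With nothing consumed, the feed needs 7.42 s of its 12.0 s to reach that. After the feed stops, 3.00 s remain, less than Wednesday's starting partner lifetime above.
- So I rank Saturday's below Wednesday's. I do not place the tanks by hand.
- The forecast gives Thursday's 47.1 %, Tuesday's 64.6 %, Saturday's 46.5 % and Wednesday's 61.8 %. It names Tuesday's best, saying “the 75 s tank gets nearest the partner-limited, reversibility-capped yield”.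
- The simulation gives Tuesday's best, as the forecast said, with Thursday's at 47.1 %, Tuesday's at 64.6 %, Saturday's at 47.1 % and Wednesday's at 61.5 %. With the quench step struck out, Tuesday's tank gives 73.9 %. Tuesday's tank holds substrate at 1.77 × 10⁻⁴ M and partner at 1.49 × 10⁻⁴ M, so its impurity balance leaves 2.24 × 10⁻⁵ M, and the forward odds there stand at 3.84.

(The numbers of this flask were set for the occasion; the result is computed.)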